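The C1–C5 stretch of the acid chain (oxygen on C5, carbonyl-level C1 and C3, methyls on C2 and C4) is read as a 3,5-dimethyl-2,3-dihydro-4H-pyran-4-one ring whose oxygen is the C5 oxygen and whose O–C1 bond is opened later. One BF3-promoted diene–aldehyde cyclocondensation forms C4–C5 and O–C1, closes that ring and sets C4 and C5 from the single purchased centre C6. Its precursors are a 1-methoxy-3-silyloxy pentadiene from 3-pentanone and the (S)-α-methyl-β-benzyloxy aldehyde from the Roche ester. The ring then delivers C2 and C3, C7 is grown into the γ-pyranone, and esterification with an aldol-derived keto alcohol and late oxidation finish the target.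

Key step: step 6

Remark: C1–C7 denote the acid chain (C1 ester carbonyl, C7 the pyranone carbon carrying the chain) and C1'–C9' the nonane of the alcohol part; in the target C5' bears two identical (R)-configured arms and is not a stereocentre, so its configuration in intermediates is of no consequence.

Step 1
Reactants: 1 methyl (S)-3-hydroxy-2-methylpropanoate
Product: 2 methyl (S)-3-(benzyloxy)-2-methylpropanoate
Conditions: BnOC(=NH)CCl3, TfOH (cat.), CH2Cl2–cyclohexane, 0 °C → rt
Reagents that add atoms: benzyl 2,2,2-trichloroacetimidate, N=C(OCc1ccccc1)C(Cl)(Cl)Cl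
Why: Acid-catalysed O-benzylation with the trichloroacetimidate avoids base, so the α-stereocentre of the β-hydroxy ester should be untouched.

Step 2
Reactants: 2 methyl (S)-3-(benzyloxy)-2-methylpropanoate
Product: 3 (S)-3-(benzyloxy)-2-methylpropanal
Conditions: i-Bu2AlH, CH2Cl2, −78 °C; aq. potassium sodium tartrate (KNaC4H4O6)
Reagents that add atoms: none
Why: Partial ester reduction stops at the aluminium hemiacetal at −78 °C and releases the aldehyde only on work-up; the configurationally sensitive aldehyde is used crude and at once.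

Step 3
Reactants: 4 3-pentanone; 5 methyl formate
Product: 6 sodium 2-methyl-3-oxopent-1-en-1-olate
Conditions: NaOMe, Et2O, 0 °C → rt; salt collected by filtration
Reagents that add atoms: sodium methoxide, C[O-].[Na+]
Why: Crossed Claisen condensation (formylation) of the ketone with the non-enolisable formate is driven by formation of the stabilised 1,3-dicarbonyl anion.

Step 4
Reactants: 6 sodium 2-methyl-3-oxopent-1-en-1-olate
Product: 7 (E)-1-methoxy-2-methylpent-1-en-3-one
Conditions: Me2SO4, DMF, 0 °C → rt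
Reagents that add atoms: dimethyl sulfate, COS(=O)(=O)OC
Why: O-alkylation of the ambident 1,3-dicarbonyl anion by a hard electrophile in a dipolar aprotic solvent should give the β-methoxy enone with the methoxy group trans to the acyl group.

Step 5
Reactants: 7 (E)-1-methoxy-2-methylpent-1-en-3-one
Product: 8 (1E,3Z)-1-methoxy-2-methyl-3-(trimethylsilyloxy)penta-1,3-diene
Conditions: Me3SiOTf, Et3N, Et2O, 0 °C
Reagents that add atoms: trimethylsilyl trifluoromethanesulfonate, C[Si](C)(C)OS(=O)(=O)C(F)(F)F
Why: Soft enolisation and O-silylation of the ethyl ketone with silyl triflate and amine should give the (Z)-enol silane and hence the (1E,3Z)-diene.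

Step 6
Reactants: 3 (S)-3-(benzyloxy)-2-methylpropanal; 8 (1E,3Z)-1-methoxy-2-methyl-3-(trimethylsilyloxy)penta-1,3-diene
Product: 10 (2R,3R)-2-[(S)-1-(benzyloxy)propan-2-yl]-3,5-dimethyl-2,3-dihydro-4H-pyran-4-one (2,3-trans), via open-chain aldol adduct 9 (not isolated)
Conditions: BF3·OEt2, CH2Cl2, −78 °C; then CF3CO2H, CH2Cl2, rt
Reagents that add atoms: none
Why: BF3 binds the aldehyde oxygen and the enol silane terminus of 8 adds through an open, antiperiplanar Mukaiyama-type transition state to form C4–C5; acid then drives 6-endo-trig addition of the C5 oxygen to C1 of the β-methoxy enone and loss of methanol, which forms O–C1 and closes the dihydropyranone ring. The closest known reaction type is the Lewis acid-mediated cyclocondensation of 1-alkoxy-3-silyloxy dienes with aldehydes (Mukaiyama aldol followed by oxa-Michael addition–elimination). C5 is set by the purchased C6 centre through Felkin–Anh addition (5,6-syn), and C4 is set relative to C5 by the anti preference of the (Z)-enol silane in the open transition state, which appears as the 2,3-trans ring. The step needs Felkin facial selectivity together with anti topicity: BF3 has one coordination site and cannot chelate the benzyloxy oxygen, so the Felkin pathway is not overridden, and the stepwise BF3 pathway is the one that leads to trans products. Any cis isomer at C4 can still be corrected, because that centre is α to the ketone and should equilibrate to the diequatorial arrangement in step 7.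

Step 7
Reactants: 10 (2R,3R)-2-[(S)-1-(benzyloxy)propan-2-yl]-3,5-dimethyl-2,3-dihydro-4H-pyran-4-one
Product: 11 (2S,3S,5R,6R)-6-[(S)-1-(benzyloxy)propan-2-yl]-2-methoxy-3,5-dimethyltetrahydro-4H-pyran-4-one (methoxy axial; both methyls and the side chain equatorial)
Conditions: camphorsulfonic acid (cat.), MeOH, rt, to equilibrium
Reagents that add atoms: methanol, CO
Why: Acid-catalysed conjugate addition of methanol to the vinylogous ester through the C1 oxocarbenium ion gives the 2-methoxy tetrahydropyranone, and under these enolising, reversible conditions the new C2 methyl should settle equatorial and the methoxy group axial (anomeric effect).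

Step 8
Reactants: 11 the 2-methoxy tetrahydropyran-4-one
Product: 12 (2S,3R,4R,5S,6R)-6-[(S)-1-(benzyloxy)propan-2-yl]-2-methoxy-3,5-dimethyltetrahydro-2H-pyran-4-ol (4-OH axial, cis to both methyls)
Conditions: LiBH(s-Bu)3 (L-Selectride), THF, −78 °C; then H2O
Reagents that add atoms: none
Why: The bulky trialkylborohydride attacks the conformationally locked ketone along the equatorial trajectory (the axial face is also screened by the axial methoxy group), so the C3 hydroxyl should emerge axial, which completes the all-cis C2–C4 array.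

Step 9
Reactants: 12 the axial alcohol
Product: 13 tert-butyldimethylsilyl ether of 12
Conditions: t-BuMe2SiOTf, 2,6-lutidine, CH2Cl2, −78 → 0 °C
Reagents that add atoms: tert-butyldimethylsilyl trifluoromethanesulfonate, CC(C)(C)[Si](C)(C)OS(=O)(=O)C(F)(F)F
Why: A silyl triflate with a hindered pyridine base silylates the hindered axial secondary alcohol at low temperature while the methyl acetal is left alone.

Step 10
Reactants: 13 the silylated methyl acetal
Product: 14 (3R,4R,5R,6R)-6-[(S)-1-(benzyloxy)propan-2-yl]-4-(tert-butyldimethylsilyloxy)-3,5-dimethyltetrahydro-2H-pyran-2-one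
Conditions: m-CPBA, BF3·OEt2, CH2Cl2, 0 °C
Reagents that add atoms: 3-chloroperoxybenzoic acid, OOC(=O)c1cccc(Cl)c1
Why: The Lewis acid ionises the methyl acetal to the oxocarbenium ion, the peracid traps it and the peroxy acetal fragments to the δ-lactone (peracid oxidation of lactol ethers), with no stereocentre involved.

Step 11
Reactants: 14 the benzyl ether lactone
Product: 15 (3R,4R,5R,6R)-4-(tert-butyldimethylsilyloxy)-6-[(S)-1-hydroxypropan-2-yl]-3,5-dimethyltetrahydro-2H-pyran-2-one
Conditions: H2 (1 atm), Pd/C, EtOAc, rt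
Reagents that add atoms: none
Why: Hydrogenolysis of the benzyl ether over palladium leaves the silyl ether and the lactone untouched.

Step 12
Reactants: 15 the primary alcohol
Product: 16 aldehyde of 15 (CH2OH oxidised to CHO, all centres as in 15)
Conditions: Dess–Martin periodinane, pyridine, CH2Cl2, 0 °C → rt
Reagents that add atoms: none
Why: Dess–Martin oxidation under buffered, non-basic conditions should give the α-chiral β-acyloxy aldehyde without epimerisation or β-elimination; it is used without delay.

Step 13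
Reactants: 17 3-methylpentane-2,4-dione
Product: 18 (E)-4-methoxy-3-methylpent-3-en-2-one (alkene geometry without consequence)
Conditions: HC(OMe)3, MeOH, H2SO4 (cat.), rt
Reagents that add atoms: trimethyl orthoformate, COC(OC)OC
Why: Acid-catalysed enol ether formation with the orthoester can give only one regioisomer from the symmetric 1,3-diketone.

Step 14
Reactants: 18 (E)-4-methoxy-3-methylpent-3-en-2-one
Product: 20 (E)-5-methoxy-4-methylhex-4-en-3-one, via lithium enolate 19 (not isolated)
Conditions: LiN(i-Pr)2, THF, −78 °C; MeI, −78 → 0 °C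
Reagents that add atoms: iodomethane, CI
Why: Kinetic deprotonation of the vinylogous ester occurs at the α′ methyl group (Stork–Danheiser-type enolate) and C-methylation gives the ethyl ketone.

Step 15
Reactants: 20 (E)-5-methoxy-4-methylhex-4-en-3-one; 16 the lactone aldehyde
Product: 22 aldol adduct of 16 and 20 (mixture at the new carbinol and α-methyl centres), via lithium enolate 21 (not isolated)
Conditions: 20, LiN(i-Pr)2, THF, −78 °C; then 16, −78 °C; AcOH quench
Reagents that add atoms: none
Why: The kinetic α′ lithium enolate adds to the aldehyde at −78 °C (aldol addition) far faster than it can deprotonate the lactone; the two new centres are not controlled, because both are erased in steps 16 and 17.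

Step 16
Reactants: 22 the aldol adduct
Product: 23 1,3-diketone (C7 ketone; the carbon between the carbonyls is stereolabile)
Conditions: Dess–Martin periodinane, pyridine, CH2Cl2, rt
Reagents that add atoms: none
Why: Dess–Martin oxidation converts the β-hydroxy ketone into the 1,3-diketone under mild, non-basic conditions.

Step 17
Reactants: 23 the 1,3-diketone
Product: 24 lactone of 14 in which the side chain is 1-(3,5,6-trimethyl-4-oxo-4H-pyran-2-yl)ethyl (all centres as in 14)
Conditions: TsOH·H2O (cat.), CH2Cl2, rt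
Reagents that add atoms: none
Why: The enol oxygen of the C7 carbonyl adds 6-endo to the β-methoxy enone and methanol is lost, an acid-mediated γ-pyranone synthesis from acylated vinylogous esters; the diketone enolises between its carbonyls, so C6 should keep its configuration.

Step 18
Reactants: 24 the pyranone lactone
Product: 27 seco acid: 3-(tert-butyldimethylsilyloxy)-2,4-dimethyl-5-(triethylsilyloxy)-6-(3,5,6-trimethyl-4-oxo-4H-pyran-2-yl)heptanoic acid (2,3-anti, 3,4-anti, 4,5-anti, 5,6-syn), via lithium carboxylate 25 (not isolated), via bis-triethylsilyl derivative 26 (not isolated)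
Conditions: LiOH, THF–H2O, 0 °C; evaporate, PhMe azeotrope; Et3SiOTf, 2,6-lutidine, CH2Cl2, −78 → 0 °C; then aq. citric acid, THF, 0 °C
Reagents that add atoms: lithium hydroxide, [Li+].[OH-]; triethylsilyl trifluoromethanesulfonate, CC[Si](CC)(CC)OS(=O)(=O)C(F)(F)F
Why: Saponification gives the carboxylate, which cannot relactonise; exhaustive silylation then caps the C5 hydroxyl, and the far more labile silyl ester is hydrolysed selectively by mild aqueous acid.

Step 19
Reactants: 28 (S)-4-benzyl-3-propionyloxazolidin-2-one; 29 propanal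
Product: 31 (S)-4-benzyl-3-[(2S,3R)-3-hydroxy-2-methylpentanoyl]oxazolidin-2-one, via boron enolate 30 (not isolated)
Conditions: n-Bu2BOTf, i-Pr2NEt, CH2Cl2, 0 °C; EtCHO, −78 → 0 °C; H2O2, MeOH, pH 7 buffer
Reagents that add atoms: none
Why: Evans syn aldol: the (Z)-boron enolate reacts through a chair Zimmerman–Traxler transition state on the face away from the benzyl group, which should give the (2S,3R) syn adduct.

Step 20
Reactants: 31 the Evans aldol adduct
Product: 32 (2S,3R)-3-hydroxy-N-methoxy-N,2-dimethylpentanamide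
Conditions: MeNHOMe, AlMe3, CH2Cl2, −20 °C → rt
Reagents that add atoms: N,O-dimethylhydroxylamine, CNOC
Why: Transamination of the imide by the aluminium amide (Weinreb amide formation) removes the auxiliary without touching either stereocentre.

Step 21
Reactants: 32 the hydroxy Weinreb amide
Product: 33 (2S,3R)-N-methoxy-N,2-dimethyl-3-(triethylsilyloxy)pentanamide
Conditions: Et3SiCl, imidazole, DMF, rt
Reagents that add atoms: chlorotriethylsilane, CC[Si](Cl)(CC)CC
Why: Routine silylation of an unhindered secondary alcohol.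

Step 22
Reactants: 33 the silylated Weinreb amide
Product: 34 (2S,3R)-2-methyl-3-(triethylsilyloxy)pentanal
Conditions: i-Bu2AlH, THF, −78 °C; aq. potassium sodium tartrate (KNaC4H4O6)
Reagents that add atoms: none
Why: Reduction of the Weinreb amide stops at the chelated tetrahedral intermediate, which gives the aldehyde only on work-up.

Step 23
Reactants: 4 3-pentanone; 34 (2S,3R)-2-methyl-3-(triethylsilyloxy)pentanal
Product: 36 (4R,5R,6R,7R)-5-hydroxy-4,6-dimethyl-7-(triethylsilyloxy)nonan-3-one, via enol borinate 35 (not isolated)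
Conditions: (c-C6H11)2BCl, Et3N, Et2O, 0 °C; 34, −78 → −20 °C; H2O2, MeOH, pH 7 buffer
Reagents that add atoms: none
Why: Anti-selective boron aldol: the (E)-enol dicyclohexylborinate reacts through a chair transition state (4',5'-anti), and (E)-enolates add to α-methyl aldehydes with Felkin selectivity (5',6'-syn), so C4' should be set as R relative to the auxiliary-derived C6'.

Step 24
Reactants: 27 the seco acid; 36 the keto alcohol
Product: 38 ester of 27 with the C5' hydroxyl of 36, via mixed anhydride 37 (not isolated)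
Conditions: 2,4,6-Cl3C6H2COCl, Et3N, THF, rt; then 36, DMAP, PhMe, rt
Reagents that add atoms: none
Why: Yamaguchi esterification: DMAP attacks the mixed anhydride at the less hindered aliphatic carbonyl and the acylpyridinium ion acylates the secondary alcohol; no stereocentre is formed.

Step 25
Reactants: 38 the fully protected ester
Product: 39 diol (C5 and C7' hydroxyls free, C3 silyl ether retained)
Conditions: HF·pyridine, pyridine, THF, 0 °C; used at once
Reagents that add atoms: none
Why: Buffered HF·pyridine cleaves the two secondary triethylsilyl ethers much faster than the tert-butyldimethylsilyl ether flanked by two branched carbons; the diol is oxidised immediately so that the C5 hydroxyl has little time to attack the hindered ester.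

Step 26
Reactants: 39 the diol
Product: 40 3-O-tert-butyldimethylsilyl ether of the target
Conditions: Dess–Martin periodinane, pyridine, CH2Cl2, 0 °C → rt
Reagents that add atoms: none
Why: Double Dess–Martin oxidation gives the C5 and C7' ketones under buffered conditions, makes C5' non-stereogenic, and creates the epimerisable C6 ketone only at the penultimate stage.

Step 27
Reactants: 40 the silylated target
Product: 41 (4R,6R)-4,6-dimethyl-3,7-dioxononan-5-yl (2R,3R,4S,6S)-3-hydroxy-2,4-dimethyl-5-oxo-6-(3,5,6-trimethyl-4-oxo-4H-pyran-2-yl)heptanoate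
Conditions: aq. HF, MeCN, 0 °C → rt
Reagents that add atoms: none
Why: Acidic fluoride desilylation avoids the base that would cause β-elimination, retro-aldol cleavage or epimerisation at C6.

Compound list
1 | methyl (S)-3-hydroxy-2-methylpropanoate | COC(=O)[C@@H](C)CO | starting material
2 | methyl (S)-3-(benzyloxy)-2-methylpropanoate | COC(=O)[C@@H](C)COCc1ccccc1 | intermediate
3 | (S)-3-(benzyloxy)-2-methylpropanal | O=C[C@@H](C)COCc1ccccc1 | intermediate
4 | 3-pentanone | CCC(=O)CC | starting material
5 | methyl formate | COC=O | starting material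
6 | sodium 2-methyl-3-oxopent-1-en-1-olate (delocalised anion, no fixed C=C geometry) | CCC(=O)C(C)=C[O-].[Na+] | intermediate
7 | (E)-1-methoxy-2-methylpent-1-en-3-one | CO/C=C(C)/C(=O)CC | intermediate
8 | (1E,3Z)-1-methoxy-2-methyl-3-(trimethylsilyloxy)penta-1,3-diene | CO/C=C(C)/C(O[Si](C)(C)C)=C/C | intermediate
9 | (1E,4R,5R,6S)-7-(benzyloxy)-5-hydroxy-1-methoxy-2,4,6-trimethylhept-1-en-3-one (present in the flask as its O-boron or O-silyl derivative) | CO/C=C(C)/C(=O)[C@H](C)[C@H](O)[C@@H](C)COCc1ccccc1 | intermediate (not isolated)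
10 | (2R,3R)-2-[(S)-1-(benzyloxy)propan-2-yl]-3,5-dimethyl-2,3-dihydro-4H-pyran-4-one | CC1=CO[C@H]([C@@H](C)COCc2ccccc2)[C@@H](C)C1=O | intermediate
11 | (2S,3S,5R,6R)-6-[(S)-1-(benzyloxy)propan-2-yl]-2-methoxy-3,5-dimethyltetrahydro-4H-pyran-4-one | CO[C@@H]1[C@H](C)C(=O)[C@H](C)[C@@H]([C@@H](C)COCc2ccccc2)O1 | intermediate
12 | (2S,3R,4R,5S,6R)-6-[(S)-1-(benzyloxy)propan-2-yl]-2-methoxy-3,5-dimethyltetrahydro-2H-pyran-4-ol | CO[C@@H]1[C@H](C)[C@H](O)[C@H](C)[C@@H]([C@@H](C)COCc2ccccc2)O1 | intermediate
13 | tert-butyldimethylsilyl ether of 12 | CO[C@@H]1[C@H](C)[C@H](O[Si](C)(C)C(C)(C)C)[C@H](C)[C@@H]([C@@H](C)COCc2ccccc2)O1 | intermediate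
14 | (3R,4R,5R,6R)-6-[(S)-1-(benzyloxy)propan-2-yl]-4-(tert-butyldimethylsilyloxy)-3,5-dimethyltetrahydro-2H-pyran-2-one | O=C1[C@H](C)[C@H](O[Si](C)(C)C(C)(C)C)[C@H](C)[C@@H]([C@@H](C)COCc2ccccc2)O1 | intermediate
15 | (3R,4R,5R,6R)-4-(tert-butyldimethylsilyloxy)-6-[(S)-1-hydroxypropan-2-yl]-3,5-dimethyltetrahydro-2H-pyran-2-one | O=C1[C@H](C)[C@H](O[Si](C)(C)C(C)(C)C)[C@H](C)[C@@H]([C@@H](C)CO)O1 | intermediate
16 | aldehyde of 15 (side chain 1-oxopropan-2-yl, configuration unchanged) | O=C1[C@H](C)[C@H](O[Si](C)(C)C(C)(C)C)[C@H](C)[C@@H]([C@@H](C)C=O)O1 | intermediate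
17 | 3-methylpentane-2,4-dione | CC(=O)C(C)C(C)=O | starting material
18 | (E)-4-methoxy-3-methylpent-3-en-2-one | CO/C(C)=C(C)/C(C)=O | intermediate
19 | lithium α′-enolate of 18 | CO/C(C)=C(C)/C(=C)O[Li] | intermediate (not isolated)
20 | (E)-5-methoxy-4-methylhex-4-en-3-one | CO/C(C)=C(C)/C(=O)CC | intermediate
21 | lithium α′-enolate of 20 (enolate geometry not controlled) | CO/C(C)=C(C)/C(O[Li])=CC | intermediate (not isolated)
22 | aldol adduct of 16 and 20 (mixture at the carbinol and adjacent methyl-bearing carbon) | O=C1[C@H](C)[C@H](O[Si](C)(C)C(C)(C)C)[C@H](C)[C@@H]([C@@H](C)C(O)C(C)C(=O)/C(C)=C(C)/OC)O1 | intermediate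
23 | 1,3-diketone from 22 (carbon between the carbonyls stereolabile) | O=C1[C@H](C)[C@H](O[Si](C)(C)C(C)(C)C)[C@H](C)[C@@H]([C@@H](C)C(=O)C(C)C(=O)/C(C)=C(C)/OC)O1 | intermediate
24 | lactone of 14 with 1-(3,5,6-trimethyl-4-oxo-4H-pyran-2-yl)ethyl side chain | O=C1[C@H](C)[C@H](O[Si](C)(C)C(C)(C)C)[C@H](C)[C@@H]([C@@H](C)c2oc(C)c(C)c(=O)c2C)O1 | intermediate
25 | lithium salt of the 5-hydroxy seco acid | [Li+].[O-]C(=O)[C@H](C)[C@H](O[Si](C)(C)C(C)(C)C)[C@H](C)[C@H](O)[C@@H](C)c1oc(C)c(C)c(=O)c1C | intermediate (not isolated)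
26 | triethylsilyl ester of 27 | CC[Si](CC)(CC)OC(=O)[C@H](C)[C@H](O[Si](C)(C)C(C)(C)C)[C@H](C)[C@H](O[Si](CC)(CC)CC)[C@@H](C)c1oc(C)c(C)c(=O)c1C | intermediate (not isolated)
27 | 3-(tert-butyldimethylsilyloxy)-2,4-dimethyl-5-(triethylsilyloxy)-6-(3,5,6-trimethyl-4-oxo-4H-pyran-2-yl)heptanoic acid (2,3-anti, 3,4-anti, 4,5-anti, 5,6-syn) | OC(=O)[C@H](C)[C@H](O[Si](C)(C)C(C)(C)C)[C@H](C)[C@H](O[Si](CC)(CC)CC)[C@@H](C)c1oc(C)c(C)c(=O)c1C | intermediate
28 | (S)-4-benzyl-3-propionyloxazolidin-2-one | CCC(=O)N1C(=O)OC[C@@H]1Cc1ccccc1 | starting material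
29 | propanal | CCC=O | starting material
30 | (Z)-di-n-butylboron enolate of 28 | C/C=C(\OB(CCCC)CCCC)N1C(=O)OC[C@@H]1Cc1ccccc1 | intermediate (not isolated)
31 | (S)-4-benzyl-3-[(2S,3R)-3-hydroxy-2-methylpentanoyl]oxazolidin-2-one | O=C([C@@H](C)[C@H](O)CC)N1C(=O)OC[C@@H]1Cc1ccccc1 | intermediate
32 | (2S,3R)-3-hydroxy-N-methoxy-N,2-dimethylpentanamide | CON(C)C(=O)[C@@H](C)[C@H](O)CC | intermediate
33 | (2S,3R)-N-methoxy-N,2-dimethyl-3-(triethylsilyloxy)pentanamide | CON(C)C(=O)[C@@H](C)[C@H](O[Si](CC)(CC)CC)CC | intermediate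
34 | (2S,3R)-2-methyl-3-(triethylsilyloxy)pentanal | O=C[C@@H](C)[C@H](O[Si](CC)(CC)CC)CC | intermediate
35 | (E)-enol dicyclohexylborinate of 3-pentanone | CC/C(OB(C1CCCCC1)C1CCCCC1)=C\C | intermediate (not isolated)
36 | (4R,5R,6R,7R)-5-hydroxy-4,6-dimethyl-7-(triethylsilyloxy)nonan-3-one | CCC(=O)[C@H](C)[C@H](O)[C@@H](C)[C@H](O[Si](CC)(CC)CC)CC | intermediate
37 | mixed anhydride of 27 with 2,4,6-trichlorobenzoic acid | O=C(OC(=O)c1c(Cl)cc(Cl)cc1Cl)[C@H](C)[C@H](O[Si](C)(C)C(C)(C)C)[C@H](C)[C@H](O[Si](CC)(CC)CC)[C@@H](C)c1oc(C)c(C)c(=O)c1C | intermediate (not isolated)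
38 | ester of 27 with the C5' hydroxyl of 36 | CCC(=O)[C@H](C)[C@H](OC(=O)[C@H](C)[C@H](O[Si](C)(C)C(C)(C)C)[C@H](C)[C@H](O[Si](CC)(CC)CC)[C@@H](C)c1oc(C)c(C)c(=O)c1C)[C@@H](C)[C@H](O[Si](CC)(CC)CC)CC | intermediate
39 | diol from 38 (C5 and C7' hydroxyls free) | CCC(=O)[C@H](C)[C@H](OC(=O)[C@H](C)[C@H](O[Si](C)(C)C(C)(C)C)[C@H](C)[C@H](O)[C@@H](C)c1oc(C)c(C)c(=O)c1C)[C@@H](C)[C@H](O)CC | intermediate
40 | 3-O-tert-butyldimethylsilyl ether of the target | CCC(=O)[C@H](C)C(OC(=O)[C@H](C)[C@H](O[Si](C)(C)C(C)(C)C)[C@H](C)C(=O)[C@@H](C)c1oc(C)c(C)c(=O)c1C)[C@@H](C)C(=O)CC | intermediate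
41 | (4R,6R)-4,6-dimethyl-3,7-dioxononan-5-yl (2R,3R,4S,6S)-3-hydroxy-2,4-dimethyl-5-oxo-6-(3,5,6-trimethyl-4-oxo-4H-pyran-2-yl)heptanoate | CCC(=O)[C@H](C)C(OC(=O)[C@H](C)[C@H](O)[C@H](C)C(=O)[C@@H](C)c1oc(C)c(C)c(=O)c1C)[C@@H](C)C(=O)CC | target

Total step count: 27. Longest linear sequence: 18 steps (3-pentanone to 41 through steps 3–12, 15–18 and 24–27).

Steps most likely to fail

Step 6. What may go wrong: insufficient Felkin facial selectivity or insufficient anti topicity in the open transition state, giving diastereomers at C5 or C4. The fallback replaces the open Lewis acid pathway by a closed boron aldol. It sets out from 7 and 3: 7 is enolised with (c-C6H11)2BCl and Et3N to the (E)-enol dicyclohexylborinate of 7 F1, which should add to 3 in an anti, Felkin-selective aldol reaction to give the open-chain adduct 9, now isolated after oxidative work-up. Treatment of 9 with CF3CO2H closes the ring and returns to the route at 10.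

Step 24. What may go wrong: acyl transfer to the doubly flanked secondary hydroxyl may be too slow, so that the activated acid decomposes or the acylated β-hydroxy ketone eliminates. The fallback changes the alcohol partner to one whose hydroxyl is flanked by two sp2 carbons. It sets out from 36: silylation (t-BuMe2SiOTf, 2,6-lutidine) gives the C5' tert-butyldimethylsilyl ether of 36 F2, and buffered HF·pyridine removes the triethylsilyl group to give the C7' alcohol F3. Dess–Martin oxidation gives the silylated diketone F4, and aq. HF in MeCN frees (4R,6R)-5-hydroxy-4,6-dimethylnonane-3,7-dione F5. Yamaguchi coupling of F5 with 27 (through 37) gives the diketo ester F6, buffered HF·pyridine gives its C5 alcohol F7, and Dess–Martin oxidation returns to the route at 40.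

Step 25. What may go wrong: the liberated C5 hydroxyl may attack the ester intramolecularly (relactonisation with loss of the alcohol part) before it is oxidised. The fallback installs the C5 ketone before the coupling. It sets out from 24: LiOH gives 25, which is alkylated in DMF with allyl bromide to the allyl 5-hydroxy ester F8. Immediate Dess–Martin oxidation gives the allyl 5-keto ester F9, and Pd(PPh3)4 with PhSiH3 removes the allyl group under neutral conditions to give the 5-keto acid F10. Its Yamaguchi mixed anhydride F11 is coupled with 36 to the keto ester F12, buffered HF·pyridine removes the single triethylsilyl group to give the C7' alcohol F13, and Dess–Martin oxidation returns to the route at 40.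

Further compounds
F1 | step 6 | (E)-enol dicyclohexylborinate of 7 | CO/C=C(C)/C(OB(C1CCCCC1)C1CCCCC1)=C\C
F2 | step 24 | C5' tert-butyldimethylsilyl ether of 36 | CCC(=O)[C@H](C)[C@H](O[Si](C)(C)C(C)(C)C)[C@@H](C)[C@H](O[Si](CC)(CC)CC)CC
F3 | step 24 | C7' alcohol from F2 | CCC(=O)[C@H](C)[C@H](O[Si](C)(C)C(C)(C)C)[C@@H](C)[C@H](O)CC
F4 | step 24 | (4R,6R)-5-(tert-butyldimethylsilyloxy)-4,6-dimethylnonane-3,7-dione | CCC(=O)[C@H](C)C(O[Si](C)(C)C(C)(C)C)[C@@H](C)C(=O)CC
F5 | step 24 | (4R,6R)-5-hydroxy-4,6-dimethylnonane-3,7-dione | CCC(=O)[C@H](C)C(O)[C@@H](C)C(=O)CC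
F6 | step 24 | ester of 27 with F5 | CCC(=O)[C@H](C)C(OC(=O)[C@H](C)[C@H](O[Si](C)(C)C(C)(C)C)[C@H](C)[C@H](O[Si](CC)(CC)CC)[C@@H](C)c1oc(C)c(C)c(=O)c1C)[C@@H](C)C(=O)CC
F7 | step 24 | C5 alcohol from F6 | CCC(=O)[C@H](C)C(OC(=O)[C@H](C)[C@H](O[Si](C)(C)C(C)(C)C)[C@H](C)[C@H](O)[C@@H](C)c1oc(C)c(C)c(=O)c1C)[C@@H](C)C(=O)CC
F8 | step 25 | allyl 5-hydroxy ester from 25 | C=CCOC(=O)[C@H](C)[C@H](O[Si](C)(C)C(C)(C)C)[C@H](C)[C@H](O)[C@@H](C)c1oc(C)c(C)c(=O)c1C
F9 | step 25 | allyl 5-keto ester | C=CCOC(=O)[C@H](C)[C@H](O[Si](C)(C)C(C)(C)C)[C@H](C)C(=O)[C@@H](C)c1oc(C)c(C)c(=O)c1C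
F10 | step 25 | 5-keto acid | OC(=O)[C@H](C)[C@H](O[Si](C)(C)C(C)(C)C)[C@H](C)C(=O)[C@@H](C)c1oc(C)c(C)c(=O)c1C
F11 | step 25 | mixed anhydride of F10 with 2,4,6-trichlorobenzoic acid | O=C(OC(=O)c1c(Cl)cc(Cl)cc1Cl)[C@H](C)[C@H](O[Si](C)(C)C(C)(C)C)[C@H](C)C(=O)[C@@H](C)c1oc(C)c(C)c(=O)c1C
F12 | step 25 | ester of F10 with 36 | CCC(=O)[C@H](C)[C@H](OC(=O)[C@H](C)[C@H](O[Si](C)(C)C(C)(C)C)[C@H](C)C(=O)[C@@H](C)c1oc(C)c(C)c(=O)c1C)[C@@H](C)[C@H](O[Si](CC)(CC)CC)CC
F13 | step 25 | C7' alcohol from F12 | CCC(=O)[C@H](C)[C@H](OC(=O)[C@H](C)[C@H](O[Si](C)(C)C(C)(C)C)[C@H](C)C(=O)[C@@H](C)c1oc(C)c(C)c(=O)c1C)[C@@H](C)[C@H](O)CC
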